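The east run kept 29% of left-handed substrate at 6.00 h, with left-handed product near 22%. The meeting took this leftover first. One colleague held that the coupling partner is the limiting reagent there, since the north run, charged with more of it, reached 39%.

all flasks: left-handed substrate 0.50 M; right-handed substrate 0.50 M; precatalyst 25 mM
- east: coupling partner 0.25 M; run made earlier
- north: coupling partner 0.38 M; run made earlier
- flask: coupling partner 0.500 M

| run | time / h | left-handed product / % | left-handed substrate / % |
|---|---|---|---|
| east | 0.500 | 5 | 47 |
| east | 0.833 | 9 | 39 |
| east | 1.33 | 17 | 30 |
| east | 2.50 | 23 | 25 |
| east | 4.00 | 20 | 27 |
| east | 6.00 | 22 | 29 |
| north | 1.00 | 21 | 32 |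
| north | 2.00 | 30 | 17 |
| north | 3.00 | 29 | 16 |
| north | 4.00 | 34 | 19 |
| north | 5.00 | 33 | 14 |
| north | 6.00 | 39 | 17 |

(scatter of a reading: 2 percentage points)

* factor on the rate of making left-handed product when 10% of the left-handed substrate and right-handed substrate together are converted if precatalyst is charged twice over
* factor on the rate when 10% of the left-handed substrate and right-handed substrate together are converted if precatalyst is charged at 5.0 mM instead

- catalyst is single-handed; left-handed substrate and right-handed substrate are mirror images of each other, charged as a racemate, each of them at the stated concentration
- no earlier run changes the charge of precatalyst; that part of a forecast is a guess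

A second colleague pointed to the east start. In the east run, left-handed product read 5% at 0.500 h, then rose faster between 0.833 h and 1.33 h than before. That colleague argued that precatalyst was still turning into catalyst.

I argued that early catalyst grows in step with time, so conversion goes as charge times time squared. With the other charges held, time to a fixed conversion then goes as the inverse root of the charge of precatalyst. I called the stretch the factor on that time when the charge falls from 25 mM to 5.0 mM: 2.24.

Taking the rate as first order in coupling partner, I scaled the east start and put the conversion asked about in the new flask at 0.500 h. I took an activation time of 1.33 h, a rough guess from the east start. The factor on the rate is then the charge ratio times the active share at the stretched time over the active share at the old time. That gave me 1.49 for doubling and 0.363 for the other amount.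

The forecast gave 1.5 and 0.37, against my 0.363 on the second, holding that the response “lies between square-root and first order”.

The flask gives 1.48 and 0.373.

    coupling partner + catalyst + left-handed substrate → catalyst + left-handed product (k = 520 L² mol⁻² h⁻¹)
    coupling partner + catalyst + right-handed substrate → catalyst + right-handed product (k = 14.0 L² mol⁻² h⁻¹)
    coupling partner ⇌ dormant form (K = 0.500, k = 0.330 h⁻¹)
    precatalyst → catalyst (k = 0.450 h⁻¹)

In this flask, half of the turnover to left-handed product up to 8.00 h is done by 0.902 h, earlier than half of the activation up to that time, at 1.48 h. This flask reaches the conversion asked about at 0.440 h, so the stretch puts the 5.0 mM flask at 0.984 h. By then, activation leaves 64.2% of the catalyst charged as precatalyst, and the 5.0 mM flask holds 61.4% at that conversion.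

(The earlier runs and the new flask were computed for an exercise; noise was put on by code.)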